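The data were generated by integration on assumed constants; the scatter is artificial.

The easy step comes first: read every run by the share of substrate still left, not by the product made. Since one substrate goes for each product, the share left is one minus product over charge.

| flask | substrate | partner | time |
|---|---|---|---|
| noon | 0.120 M | 0.180 M |  |
| midnight | 0.0600 M | 0.120 M |  |
| autumn | 0.180 M | 0.180 M |  |
| dawn | 0.120 M | 0.270 M |  |
| winter | 0.0600 M | 0.0900 M | 24 min |

| noon run: time / min | noon run: [product] / M | midnight run: time / min | midnight run: [product] / M | autumn run: time / min | autumn run: [product] / M | dawn run: time / min | dawn run: [product] / M |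
|---|---|---|---|---|---|---|---|
| 1.1 | 0.0090 | 1.1 | 0.0030 | 1.1 | 0.0128 | 1.1 | 0.0108 |
| 3.2 | 0.0226 | 3.2 | 0.0100 | 3.2 | 0.0332 | 3.2 | 0.0284 |
| 6.2 | 0.0376 | 6.2 | 0.0150 | 6.2 | 0.0543 | 6.2 | 0.0457 |
| 9.8 | 0.0492 | 9.8 | 0.0221 | 9.8 | 0.0690 | 9.8 | 0.0589 |
| 14 | 0.0585 | 14 | 0.0269 | 14 | 0.0794 | 14 | 0.0682 |
| 19 | 0.0643 | 19 | 0.0314 | 19 | 0.0841 | 19 | 0.0745 |
| 24 | 0.0664 | 24 | 0.0333 | 24 | 0.0876 | 24 | 0.0756 |

(each reading ± 4 × 10⁻⁴ M)

- Overall: substrate + partner -> product.
- Constant volume, constant temperature.
- The analysis sees a species whether free or bound.
- "The second partner" is partner.
- An order is taken over about fifteen percent of the charge, up and down.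

1. how the opening rate goes with [partner] round the charge of the noon run: the exponent of the rate at two percent of substrate gone to product
2. how the opening rate goes with [substrate] round the charge of the noon run: the exponent of the rate at two percent of substrate gone to product (one fixed amount of product, the same in the runs compared)
3. product in the winter run at 24 min, as a share of the substrate charged

The noon run opens at 0.00818 M min⁻¹, which is 0.0682 min⁻¹ of its substrate charge, an apparent first-order rate. Between its last two readings it makes 4.20 × 10⁻⁴ M min⁻¹, so it has become slower by a factor of 19.5, as read. Substrate left in the noon run at 24 min is 44.7 %, a factor of 2.24. The overall equation, taken by itself, leaves 63.1 % of the noon partner, a further 1.58 if the rate goes in step with it. That leaves in the noon run a factor of 5.49, as read, which these two shares do not cover.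

The slowing adds up in the tally, the natural logarithm of charge over substrate left at 24 min, which is the fractional rate summed over the run. At noon it is 0.806, against 1.64 at the opening pace, so the noon run collects half of that pace.

The dawn run, with the noon substrate and more partner, leaves 37.0 %, a tally of 0.994. Read between these two runs, that gives the partner slope, the exponent by which the tally at 24 min goes with the charge c(partner) at fixed substrate charge, 0.518.

The midnight run has the winter substrate charge and leaves 44.5 %, a tally of 0.810. Taking its partner charge down to the winter one with this slope, which I assume holds at this lower substrate charge, gives a winter tally of 0.698, so my own reckoning is product at 50.2 % of the substrate charged.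

The forecast, holding that “This points to saturation”, gives 0.45 for the partner order, 0.85 for the substrate order and 47 % for winter, lower than my figure.

The flask gives 0.62 for the partner order, 1.0 for the substrate order and 49.6 % for winter.

    substrate + partner ⇌ product + by-product (1.098 L mol⁻¹ min⁻¹, 0.3198 L mol⁻¹ min⁻¹)
    2 partner → lost reagent (0.5886 L mol⁻¹ min⁻¹)
    2 partner ⇌ idle reagent dimer, settled at all times (13.80 L mol⁻¹)

The winter tally comes to 0.686 against the reckoned 0.698, and the slope from the midnight run to the winter run is 0.576 against 0.518. The winter run stands at 49.6 % and not at 55.1 % because of the step that turns pairs of partner into lost reagent. Without that step the winter tally is 0.801, and reckoned through the partner slope as read, this rise is worth an estimated factor of 1.35 in partner charge.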